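**Retrosynthetic overview**

- The acid is set free last, by saponification of ethyl 2-(5-hexadecylfuran-2-yl)acetate.
- That ester is assembled in one flask from three components around an intact furan ring: furan (as furan-2-yllithium), hexadecylboronic acid pinacol ester and ethyl iodoacetate. The bond between the first CH2 of the hexadecyl chain and the ring carbon is made by a 1,2-shift of the alkyl group from boron to carbon in a furan-2-yl boronate complex, triggered when the radical •CH2CO2Et enters at the other alpha-carbon.
- The boronic ester comes from hexadec-1-ene and pinacolborane by hydroboration.
- Enabling feature: the 2,5-disubstituted furan ring. Its two alpha-carbons C2 and C5 are the ends of the ring diene C2=C3–C4=C5 and both adjoin the ring oxygen, so a group entering at C5 leaves an oxygen-stabilised cation at the boron-bearing C2 (which drives the shift), and the resulting 2,5-dihydrofuran regains aromaticity by 1,4-loss of OH (from the oxidised C–B bond) at C2 and H at C5.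
- Ring order: the only ring, the furan, is bought as furan; no ring is formed, it is dearomatised and rearomatised inside the key step.

Key step: step 2

Remark on the chemistry: the target has no stereocentre and no double-bond geometry; the two stereocentres of the non-isolated 2,5-dihydrofuran intermediates of the key step would form as mixtures and are erased on aromatisation.

**Route**

Step 1
Reactants: 1 hexadec-1-ene
Product: 2 2-hexadecyl-4,4,5,5-tetramethyl-1,3,2-dioxaborolane (hexadecylboronic acid pinacol ester)
Conditions: HBpin (1.2 equiv), [Ir(cod)Cl]2 (1.5 mol%), dppm (3 mol%), CH2Cl2, rt
Reagents that add atoms: pinacolborane, CC1(C)OBOC1(C)C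
Why: The iridium-catalysed anti-Markovnikov hydroboration of a terminal alkene with pinacolborane (dppm = bis(diphenylphosphino)methane as ligand) should place boron on the terminal carbon with high regioselectivity in an addition that uses all atoms of both partners, and no stereocentre is formed.

Step 2
Reactants: 2 2-hexadecyl-4,4,5,5-tetramethyl-1,3,2-dioxaborolane, 3 furan, 4 ethyl iodoacetate
Product: 9 ethyl 2-(5-hexadecylfuran-2-yl)acetate, via furan-2-yllithium 5 (not isolated), via lithium furyl boronate complex 6 (not isolated), via 2,5-dihydrofuran boronic ester 7 (not isolated), via hemiketal 8 (not isolated)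
Conditions: 3 (1.1 equiv), n-BuLi (1.0 equiv), THF, −78 to 0 °C; 2 (1.05 equiv), −78 °C to rt; 4 (1.5 equiv), BEt3 (10 mol%), trace air, MeCN, rt; 30% H2O2, pH 7 phosphate buffer, 0 °C to rt; PPTS (cat.), CH2Cl2, rt
Reagents that add atoms: none
Why: Proposed new method: furan-2-yllithium 5 and boronic ester 2 should give the tetracoordinate boronate 6, whose electron-rich ring is attacked at the free alpha-carbon C5 by the electrophilic radical •CH2CO2Et (from 4, BEt3/O2 initiation); the boron-substituted allyl radical so formed hands an electron to the next molecule of 4 (chain), and the oxygen-stabilised cation at C2 draws the hexadecyl group from boron to C2 in a 1,2-metallate shift, which makes the hexadecyl CH2–ring C2 bond and gives 7 (direct SN2 attack of C5 of 6 on 4 would lead to the same 7). The closest known reaction types are the trifluoromethyl-radical-induced three-component coupling of furan-2-yl boronate complexes, the N-bromosuccinimide-induced Zweifel-type coupling of the same complexes and the radical-polar crossover of vinyl boronate complexes with alpha-iodo esters; new is the pairing of an alpha-ester alkyl iodide with a furyl boronate. No ring is closed: the furan ring of 3 is dearomatised to the 2,5-dihydrofuran 7 and restored when buffered H2O2 oxidises the C–B bond to hemiketal 8, which loses water by 1,4-elimination (OH from C2, H from C5) under PPTS. No stereocentre is left in 9; the two stereocentres of 7 and 8 form without control and vanish on aromatisation. The step needs attack at C5 and not at C3 or at the boron-bearing C2 (C5 is the unhindered terminus of the ring diene and attack there gives the allyl radical conjugated with boron and oxygen), migration of hexadecyl and not of a pinacol oxygen (the diol ligand does not migrate), and an ester untouched by organolithium (n-BuLi is the limiting reagent and 5 is bound as 6 before 4 is added).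

Step 3
Reactants: 9 ethyl 2-(5-hexadecylfuran-2-yl)acetate
Product: 11 2-(5-hexadecylfuran-2-yl)acetic acid, via lithium carboxylate 10 (not isolated)
Conditions: LiOH·H2O (3 equiv), THF/H2O (3:1), argon, rt; then 1 M HCl, 0 °C, to pH 3
Reagents that add atoms: lithium hydroxide, [Li+].[OH-]
Why: Saponification (acyl–oxygen cleavage by hydroxide) of the unhindered ethyl ester should proceed at room temperature, the 2,5-dialkylfuran tolerates aqueous base, and brief cold acidification should set the acid free without opening the ring.

**Compound list**

1 | hexadec-1-ene | C=CCCCCCCCCCCCCCC | starting material
2 | 2-hexadecyl-4,4,5,5-tetramethyl-1,3,2-dioxaborolane | CCCCCCCCCCCCCCCCB1OC(C)(C)C(C)(C)O1 | intermediate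
3 | furan | c1ccoc1 | starting material
4 | ethyl iodoacetate | CCOC(=O)CI | starting material
5 | furan-2-yllithium (not isolated) | [Li]c1ccco1 | intermediate
6 | lithium (furan-2-yl)(hexadecyl)(pinacolato)borate (not isolated) | [Li+].CCCCCCCCCCCCCCCC[B-]1(c2ccco2)OC(C)(C)C(C)(C)O1 | intermediate
7 | ethyl 2-[5-hexadecyl-5-(4,4,5,5-tetramethyl-1,3,2-dioxaborolan-2-yl)-2,5-dihydrofuran-2-yl]acetate, mixture of diastereomers (not isolated) | CCCCCCCCCCCCCCCCC1(B2OC(C)(C)C(C)(C)O2)C=CC(CC(=O)OCC)O1 | intermediate
8 | ethyl 2-(5-hexadecyl-5-hydroxy-2,5-dihydrofuran-2-yl)acetate, mixture of diastereomers (not isolated) | CCCCCCCCCCCCCCCCC1(O)C=CC(CC(=O)OCC)O1 | intermediate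
9 | ethyl 2-(5-hexadecylfuran-2-yl)acetate | CCCCCCCCCCCCCCCCc1ccc(CC(=O)OCC)o1 | intermediate
10 | lithium 2-(5-hexadecylfuran-2-yl)acetate (not isolated) | [Li+].CCCCCCCCCCCCCCCCc1ccc(CC(=O)[O-])o1 | intermediate
11 | 2-(5-hexadecylfuran-2-yl)acetic acid | CCCCCCCCCCCCCCCCc1ccc(CC(=O)O)o1 | target

**Step count and risks**

Total step count: 3. Longest linear sequence: 3 steps (1 → 2 → 9 → 11).

Steps most likely to fail:

1. Step 2 (proposed new method). The radical chain may fail to propagate, the electrophile may attack the boron-bearing carbon and expel the boronic ester instead of inducing the shift, or oxidation may be followed by ring opening instead of dehydration. Fallback with known chemistry: it sets out from furan-2-yllithium 5. SN2 alkylation with 1-bromohexadecane (THF, −78 °C to rt) should give 2-hexadecylfuran F1, which forms the same hexadecyl–ring bond in the classical way. Homolytic aromatic substitution of F1 at its free alpha-position with ethyl iodoacetate 4 under Fenton-type conditions (FeSO4·7H2O, H2O2, DMSO, rt) then returns to the route at ester 9. In that step methyl radicals from DMSO abstract iodine from 4, the electrophilic ester radical adds to the furan, and oxidation and loss of a proton follow.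

2. Step 3. Hydrolysis of the waxy ester may be slow and heterogeneous, and deprotonation of the CH2 between the furan ring and the ester during that time opens the way to autoxidation and Claisen-type self-condensation. Fallback: it sets out from ester 9. Lipase-catalysed hydrolysis at neutral pH (immobilised Candida antarctica lipase B, pH 7 phosphate buffer/tert-butyl methyl ether, 30 °C, pH held by titration with dilute LiOH) never generates the ester enolate. It returns to the route at lithium carboxylate 10, which is acidified as in step 3; no new compound is made (entry F0).

3. Step 1. The double bond may migrate along the chain before B–H addition, or dehydrogenative borylation may compete, giving secondary or alkenyl boronic esters that would be hard to remove from the waxy product. Fallback: it sets out from hexadec-1-ene 1. Uncatalysed hydroboration with HBBr2·SMe2 (CH2Cl2, reflux), which adds through a four-centre transition state without any metal hydride, should give hexadecyldibromoborane–dimethyl sulfide complex F2. Esterification with pinacol and Et3N (CH2Cl2, 0 °C) returns to the route at boronic ester 2.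

Further compounds
F1 | step 2 | 2-hexadecylfuran | CCCCCCCCCCCCCCCCc1ccco1
F0 | step 3 | none | none
F2 | step 1 | hexadecyldibromoborane–dimethyl sulfide complex | CCCCCCCCCCCCCCCC[B-](Br)(Br)[S+](C)C
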